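**Retrosynthetic overview**

1. Ring labels: ring A is the oxygenated dibenzofuran ring (C1–C4), ring B the other dibenzofuran benzo ring (C6–C9), ring C the catechol ring (C1'–C6'), ring D the para-phenylene ring. Asterelin A (22) comes from its ring A methyl ether 21, and 21 from macrocyclic ketone 20 by aromatizing ring C last.
2. Feature used: ring C is a 4-alkylcatechol etherified to ring D only at O–C3' (meta to the C1' chain), with C4'–OH free. C4' and C3' therefore map onto C1 (C=O) and C2 (C–Cl) of a 2-chloro-4-alkylcyclohexanone, whose C2 and C6 are equivalent before chlorination.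
3. 20 comes from chloroketone phenol 19 by forming the O–C3' bond, which closes the 18-membered ring (ring D phenoxide displaces chloride).
4. 19 comes from ketone 16, made by B-alkyl Suzuki coupling of 7-chlorodibenzofuran stilbene 10 with vinyl ketal 12 and hydrogenation. 10 comes from aldehyde 6 by Wittig reaction, and 6 from biaryl 3 (Suzuki, 1 + 2) by demethylation and furan closure by intramolecular SNAr.
5. Ring order: rings A, B and D are bought as arenes; furan ring (step 3); 18-membered ring (step 11); ring C aromatized (step 12).

Key step: step 11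

Remark: the target has no stereocentre; the two sp3 centres that ring C carries in 19 and 20 are taken through as racemic diastereomer mixtures and disappear in step 12.

**Route**

Step 1
Reactants: 1 2-bromo-3,5-dimethoxybenzaldehyde; 2 (4-chloro-2-fluorophenyl)boronic acid
Product: 3 2-(4-chloro-2-fluorophenyl)-3,5-dimethoxybenzaldehyde
Conditions: PdCl2(dppf) (3 mol %), K2CO3, dioxane/H2O, 90 °C
Reagents that add atoms: none
Why: Suzuki–Miyaura coupling; the C–Br bond ortho to the formyl group undergoes oxidative addition much faster than the aryl chloride with this catalyst, so the chloride should survive as the later coupling handle.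

Step 2
Reactants: 3 2-(4-chloro-2-fluorophenyl)-3,5-dimethoxybenzaldehyde
Product: 4 2-(4-chloro-2-fluorophenyl)-3,5-dihydroxybenzaldehyde
Conditions: BBr3 (3.5 equiv), CH2Cl2, −78 °C to rt; H2O
Reagents that add atoms: none
Why: BBr3 demethylation cleaves both aryl methyl ethers, which avoids having to distinguish them; the aldehyde is returned on aqueous work-up and the aryl fluoride and chloride are inert.

Step 3
Reactants: 4 2-(4-chloro-2-fluorophenyl)-3,5-dihydroxybenzaldehyde
Product: 6 7-chloro-3-methoxydibenzofuran-1-carbaldehyde, via caesium phenoxide of the hydroxydibenzofuran aldehyde 5 (not isolated)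
Conditions: Cs2CO3 (3 equiv), NMP, 140 °C; then MeI, rt
Reagents that add atoms: iodomethane, CI
Why: intramolecular SNAr (addition–elimination) of the phenoxide ortho to the biaryl bond on the ortho'-fluorine closes the furan ring, a known closure of 2'-fluorobiaryl-2-ols; only that oxygen can reach the fluorinated carbon, and the remaining phenoxide is then O-methylated in the same flask.

Step 4
Reactants: 7 4-benzyloxybenzyl chloride
Product: 8 (4-benzyloxybenzyl)triphenylphosphonium chloride
Conditions: PPh3, toluene, reflux
Reagents that add atoms: triphenylphosphine, c1ccc(cc1)P(c1ccccc1)c1ccccc1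
Why: SN2 quaternization of triphenylphosphine by a reactive benzylic chloride; the salt should precipitate.

Step 5
Reactants: 8 (4-benzyloxybenzyl)triphenylphosphonium chloride; 6 7-chloro-3-methoxydibenzofuran-1-carbaldehyde
Product: 10 1-[2-(4-benzyloxyphenyl)ethenyl]-7-chloro-3-methoxydibenzofuran (E/Z mixture), via benzylidene phosphorane 9 (not isolated)
Conditions: KOtBu, THF, 0 °C; then 6, 0 °C to rt
Reagents that add atoms: none
Why: Wittig olefination with a semi-stabilized ylide; an E/Z mixture is expected and is irrelevant because the alkene is hydrogenated in step 8.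

Step 6
Reactants: 11 1,4-dioxaspiro[4.5]decane-8-carbaldehyde
Product: 12 8-ethenyl-1,4-dioxaspiro[4.5]decane
Conditions: Ph3PCH3Br, KOtBu, THF, 0 °C to rt
Reagents that add atoms: methyltriphenylphosphonium bromide, C[P+](c1ccccc1)(c1ccccc1)c1ccccc1.[Br-]
Why: Wittig methylenation of an aldehyde; the ketal is stable to the basic ylide and there is no stereocentre to epimerize.

Step 7
Reactants: 12 8-ethenyl-1,4-dioxaspiro[4.5]decane; 10 1-[2-(4-benzyloxyphenyl)ethenyl]-7-chloro-3-methoxydibenzofuran
Product: 14 1-[2-(4-benzyloxyphenyl)ethenyl]-7-[2-(1,4-dioxaspiro[4.5]decan-8-yl)ethyl]-3-methoxydibenzofuran (E/Z mixture), via B-alkyl borabicyclononane 13 (not isolated)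
Conditions: 12 (1.3 equiv), 9-BBN (1.25 equiv), THF, 0 °C to rt; then 10, Pd(OAc)2 (3 mol %), SPhos (6 mol %), K3PO4 (3 M aq), THF, 65 °C
Reagents that add atoms: 9-borabicyclo[3.3.1]nonane, B1C2CCCC1CCC2 (its boron is present only in 13; it leaves only a hydrogen in 14)
Why: anti-Markovnikov hydroboration of the terminal alkene followed by B-alkyl Suzuki–Miyaura coupling with the aryl chloride, which the SPhos-ligated zerovalent palladium catalyst activates; all B–H is consumed by excess 12 before 10 is added, so the stilbene should not be hydroborated.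

Step 8
Reactants: 14 1-[2-(4-benzyloxyphenyl)ethenyl]-7-[2-(1,4-dioxaspiro[4.5]decan-8-yl)ethyl]-3-methoxydibenzofuran
Product: 15 4-(2-{7-[2-(1,4-dioxaspiro[4.5]decan-8-yl)ethyl]-3-methoxydibenzofuran-1-yl}ethyl)phenol
Conditions: H2 (1 atm), Pd/C (10 %), EtOAc/EtOH, rt
Reagents that add atoms: none
Why: one heterogeneous hydrogenation saturates the stilbene and hydrogenolyses the benzyl ether to free the ring D phenol; it is placed after step 7 so that no aryl chloride is left to be reduced, and the ketal survives the neutral medium.

Step 9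
Reactants: 15 4-(2-{7-[2-(1,4-dioxaspiro[4.5]decan-8-yl)ethyl]-3-methoxydibenzofuran-1-yl}ethyl)phenol
Product: 16 4-(2-{1-[2-(4-hydroxyphenyl)ethyl]-3-methoxydibenzofuran-7-yl}ethyl)cyclohexan-1-one
Conditions: 2 M HCl, THF, rt
Reagents that add atoms: water, O
Why: acid-catalysed hydrolysis of the dioxolane ketal; nothing else in the molecule is acid-labile.

Step 10
Reactants: 16 4-(2-{1-[2-(4-hydroxyphenyl)ethyl]-3-methoxydibenzofuran-7-yl}ethyl)cyclohexan-1-one
Product: 19 2-chloro-4-(2-{1-[2-(4-hydroxyphenyl)ethyl]-3-methoxydibenzofuran-7-yl}ethyl)cyclohexan-1-one (racemic cis/trans mixture), via bis-trimethylsilyl enol ether 17 (not isolated), via chloroketone aryl silyl ether 18 (not isolated)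
Conditions: TMSOTf (2.3 equiv), Et3N, CH2Cl2, 0 °C; volatiles removed; NCS (1.05 equiv), THF, 0 °C; then 1 M HCl
Reagents that add atoms: N-chlorosuccinimide, O=C1CCC(=O)N1Cl; trimethylsilyl triflate, C[Si](C)(C)OS(=O)(=O)C(F)(F)F (silicon present only in 17 and 18)
Why: electrophilic α-chlorination of a silyl enol ether with NCS; the symmetric ketone gives a single enol ether constitution and one chlorine per ketone, the transient aryl silyl ether keeps the phenol ring out of the chlorination, and the new C2 centre forms without control relative to C4, which is acceptable because both centres are erased later.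

Step 11
Reactants: 19 2-chloro-4-(2-{1-[2-(4-hydroxyphenyl)ethyl]-3-methoxydibenzofuran-7-yl}ethyl)cyclohexan-1-one
Product: 20 macrocyclic 2-aryloxy-4-alkylcyclohexanone (18-membered ring; ring D oxygen bonded to C2 of the cyclohexanone in place of chlorine; ring A methyl ether; racemic diastereomer mixture)
Conditions: Cs2CO3 (3 equiv), MeCN, 60 °C, 19 added by syringe pump (final concentration 2 mM), argon
Reagents that add atoms: none
Why: Cs2CO3 converts the only free phenol (ring D) into its caesium phenoxide, which attacks C2 of the chloroketone opposite to chloride in an SN2 displacement accelerated by the adjacent carbonyl, forming the O–C3' bond. The closest known reactions are the Williamson etherification of phenols with 2-chlorocyclohexanone under carbonate bases and macrocyclic Williamson ring closures at high dilution. The 18-membered ring closes in exo-tet mode, helped by the flexible sp3 ring C and by slow addition that keeps the stationary concentration low. The new oxygen-bearing centre at C2 and the existing C4 centre need no control, because C2 can epimerize next to the ketone and both centres vanish when ring C is aromatized in step 12. The step needs O-alkylation in preference to C-alkylation, HCl loss and Favorskii contraction, which the weakly basic oxygen nucleophile in a polar aprotic solvent favours, and it needs a single phenoxide, which the methyl ether on ring A guarantees. The ether constitution is fixed beforehand: C2 and C6 of the parent 4-substituted cyclohexanone are equivalent, so direct substitution, and even substitution through the α' position, can only place the aryloxy group 1,3 to the chain, which becomes C3' next to C4'–OH.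

Step 12
Reactants: 20 macrocyclic 2-aryloxy-4-alkylcyclohexanone
Product: 21 asterelin A ring A methyl ether (ring C now the 2-aryloxy-4-alkylphenol)
Conditions: Pd(OCOCF3)2 (10 mol %), 2-(dimethylamino)pyridine (20 mol %), TsOH·H2O (40 mol %), O2 (1 atm), DMSO, 80 °C
Reagents that add atoms: none
Why: palladium-catalysed aerobic dehydrogenation of a cyclohexanone to a phenol (two rounds of palladium enolate formation and β-hydride elimination, then tautomerization); both diastereomers of 20 converge on the same arene, and the aryloxy group sits α rather than β to the metal-bearing carbons, so it should not be eliminated.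

Step 13
Reactants: 21 asterelin A ring A methyl ether
Product: 22 asterelin A
Conditions: BBr3 (3 equiv), CH2Cl2, −78 to 0 °C; H2O
Reagents that add atoms: none
Why: BBr3 cleavage of the single aryl methyl ether; the diaryl ether, the dibenzofuran and the free phenol are stable to these conditions.

**Compound list**

1 | 2-bromo-3,5-dimethoxybenzaldehyde | COc1cc(OC)c(Br)c(C=O)c1 | starting material
2 | (4-chloro-2-fluorophenyl)boronic acid | OB(O)c1ccc(Cl)cc1F | starting material
3 | 2-(4-chloro-2-fluorophenyl)-3,5-dimethoxybenzaldehyde | COc1cc(OC)c(-c2ccc(Cl)cc2F)c(C=O)c1 | intermediate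
4 | 2-(4-chloro-2-fluorophenyl)-3,5-dihydroxybenzaldehyde | Oc1cc(O)c(-c2ccc(Cl)cc2F)c(C=O)c1 | intermediate
5 | caesium 7-chloro-1-formyldibenzofuran-3-olate (not isolated) | [Cs+].[O-]c1cc(C=O)c2c(c1)oc1cc(Cl)ccc12 | intermediate
6 | 7-chloro-3-methoxydibenzofuran-1-carbaldehyde | COc1cc(C=O)c2c(c1)oc1cc(Cl)ccc12 | intermediate
7 | 4-benzyloxybenzyl chloride | ClCc1ccc(OCc2ccccc2)cc1 | starting material
8 | (4-benzyloxybenzyl)triphenylphosphonium chloride | [Cl-].c1ccc(cc1)[P+](Cc1ccc(OCc2ccccc2)cc1)(c1ccccc1)c1ccccc1 | intermediate
9 | (4-benzyloxybenzylidene)triphenylphosphorane (not isolated) | c1ccc(cc1)P(=Cc1ccc(OCc2ccccc2)cc1)(c1ccccc1)c1ccccc1 | intermediate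
10 | 1-[2-(4-benzyloxyphenyl)ethenyl]-7-chloro-3-methoxydibenzofuran (E/Z mixture) | COc1cc(C=Cc2ccc(OCc3ccccc3)cc2)c2c(c1)oc1cc(Cl)ccc12 | intermediate
11 | 1,4-dioxaspiro[4.5]decane-8-carbaldehyde | O=CC1CCC2(CC1)OCCO2 | starting material
12 | 8-ethenyl-1,4-dioxaspiro[4.5]decane | C=CC1CCC2(CC1)OCCO2 | intermediate
13 | 9-[2-(1,4-dioxaspiro[4.5]decan-8-yl)ethyl]-9-borabicyclo[3.3.1]nonane (not isolated) | C(CC1CCC2(CC1)OCCO2)B1C2CCCC1CCC2 | intermediate
14 | 1-[2-(4-benzyloxyphenyl)ethenyl]-7-[2-(1,4-dioxaspiro[4.5]decan-8-yl)ethyl]-3-methoxydibenzofuran (E/Z mixture) | COc1cc(C=Cc2ccc(OCc3ccccc3)cc2)c2c(c1)oc1cc(CCC3CCC4(CC3)OCCO4)ccc12 | intermediate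
15 | 4-(2-{7-[2-(1,4-dioxaspiro[4.5]decan-8-yl)ethyl]-3-methoxydibenzofuran-1-yl}ethyl)phenol | COc1cc(CCc2ccc(O)cc2)c2c(c1)oc1cc(CCC3CCC4(CC3)OCCO4)ccc12 | intermediate
16 | 4-(2-{1-[2-(4-hydroxyphenyl)ethyl]-3-methoxydibenzofuran-7-yl}ethyl)cyclohexan-1-one | COc1cc(CCc2ccc(O)cc2)c2c(c1)oc1cc(CCC3CCC(=O)CC3)ccc12 | intermediate
17 | trimethylsilyl enol ether of 16 with the phenol as its trimethylsilyl ether (racemic; not isolated) | COc1cc(CCc2ccc(O[Si](C)(C)C)cc2)c2c(c1)oc1cc(CCC3CCC(O[Si](C)(C)C)=CC3)ccc12 | intermediate
18 | 2-chloro-4-substituted cyclohexanone with the ring D phenol as its trimethylsilyl ether (racemic cis/trans mixture; not isolated) | COc1cc(CCc2ccc(O[Si](C)(C)C)cc2)c2c(c1)oc1cc(CCC3CCC(=O)C(Cl)C3)ccc12 | intermediate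
19 | 2-chloro-4-(2-{1-[2-(4-hydroxyphenyl)ethyl]-3-methoxydibenzofuran-7-yl}ethyl)cyclohexan-1-one (racemic cis/trans mixture) | COc1cc(CCc2ccc(O)cc2)c2c(c1)oc1cc(CCC3CCC(=O)C(Cl)C3)ccc12 | intermediate
20 | macrocyclic 2-aryloxy-4-alkylcyclohexanone, 18-membered ring, ring A methyl ether (racemic diastereomer mixture) | COc1cc2c3c(c1)oc1cc(ccc13)CCC1CCC(=O)C(C1)Oc1ccc(cc1)CC2 | intermediate
21 | asterelin A ring A methyl ether | COc1cc2c3c(c1)oc1cc(ccc13)CCc1ccc(O)c(c1)Oc1ccc(cc1)CC2 | intermediate
22 | asterelin A | Oc1cc2c3c(c1)oc1cc(ccc13)CCc1ccc(O)c(c1)Oc1ccc(cc1)CC2 | target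

**Step count and risks**

Total step count: 13. Longest linear sequence: 11 steps (steps 1, 2, 3, 5, 7, 8, 9, 10, 11, 12, 13).

Steps most likely to fail:

1. Step 11 (macro-etherification). Intermolecular O-alkylation may outrun ring closure and give oligomers, and base may take the chloroketone down HCl-loss or Favorskii ring-contraction channels before the phenoxide attacks. The fallback sets out from 16 and returns to the route at 21; it replaces the halide by an epoxide as electrophile, which has no dehydrohalogenation or Favorskii channel. The bis-silyl derivative 17, made as in step 10, would be oxidized with Pd(OAc)2 in MeCN (Saegusa–Ito oxidation) and freed at the phenol on acidic work-up to give 4-(2-{1-[2-(4-hydroxyphenyl)ethyl]-3-methoxydibenzofuran-7-yl}ethyl)cyclohex-2-en-1-one F1. Nucleophilic epoxidation (H2O2, NaOH, MeOH, 0 °C; Weitz–Scheffer) would give the corresponding 2,3-epoxycyclohexanone F2. Under Cs2CO3 in MeCN at high dilution the ring D phenoxide would open the epoxide at C2, the carbon next to the carbonyl, and the β-hydroxy ketone formed would lose water to give the macrocyclic 2-aryloxycyclohex-2-enone F3; this follows the known base-mediated route from 2,3-epoxycyclohexanones and phenols to 2-aryloxycyclohex-2-enones. The conditions of step 12 would then convert F3 into 21 with only one C–C dehydrogenation left to perform.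

2. Step 12 (aromatization of ring C). The dehydrogenation may stall at the enone level, or the acidic oxidizing medium may attack the electron-rich rings or promote cyclodehydration of the aryloxy ketone onto ring D. The fallback sets out from 20 and returns at 21; it performs the two dehydrogenations one at a time under neutral conditions. Kinetic enolization with LiN(SiMe3)2 and TMSCl in THF at −78 °C on the CH2 side of the ketone would give the trimethylsilyl enol ether F4, and Pd(OAc)2 in MeCN (Saegusa–Ito) would give the 6-aryloxy-4-alkylcyclohex-2-enone F5. A second enolization with LiN(SiMe3)2 and TMSCl toward the aryloxy-bearing carbon would give the cross-conjugated silyl dienol ether F6. A second Pd(OAc)2 oxidation would give the 2,5-cyclohexadienone, which is the keto tautomer of 21 and should tautomerize to it.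

3. Step 3 (furan closure). Fluoride displacement on a ring without an activating group may be slow, and the free aldehyde may degrade under hot carbonate before closure is complete. The fallback sets out from 4 and returns at 6; it carries the carbonyl in masked form so that the closure can be forced with a strong base. Acetalization (ethylene glycol, TsOH, toluene, reflux with water removal) would give 2-[2-(4-chloro-2-fluorophenyl)-3,5-dihydroxyphenyl]-1,3-dioxolane F7. KOtBu in DMSO at 120 °C followed by MeI would close the furan and methylate the remaining phenoxide to give 2-(7-chloro-3-methoxydibenzofuran-1-yl)-1,3-dioxolane F8. 1 M HCl in THF would return aldehyde 6.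

**Further compounds**

F1 | step 11 | 4-(2-{1-[2-(4-hydroxyphenyl)ethyl]-3-methoxydibenzofuran-7-yl}ethyl)cyclohex-2-en-1-one (racemic) | COc1cc(CCc2ccc(O)cc2)c2c(c1)oc1cc(CCC3CCC(=O)C=C3)ccc12
F2 | step 11 | 2,3-epoxy-4-(2-{1-[2-(4-hydroxyphenyl)ethyl]-3-methoxydibenzofuran-7-yl}ethyl)cyclohexan-1-one (racemic diastereomer mixture) | COc1cc(CCc2ccc(O)cc2)c2c(c1)oc1cc(CCC3CCC(=O)C4OC34)ccc12
F3 | step 11 | macrocyclic 2-aryloxy-4-alkylcyclohex-2-en-1-one, ring A methyl ether (racemic) | COc1cc2c3c(c1)oc1cc(ccc13)CCC1CCC(=O)C(=C1)Oc1ccc(cc1)CC2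
F4 | step 12 | trimethylsilyl enol ether of 20 on the CH2 side (racemic diastereomer mixture) | COc1cc2c3c(c1)oc1cc(ccc13)CCC1CC=C(O[Si](C)(C)C)C(C1)Oc1ccc(cc1)CC2
F5 | step 12 | macrocyclic 6-aryloxy-4-alkylcyclohex-2-en-1-one (racemic diastereomer mixture) | COc1cc2c3c(c1)oc1cc(ccc13)CCC1C=CC(=O)C(C1)Oc1ccc(cc1)CC2
F6 | step 12 | cross-conjugated trimethylsilyl dienol ether of F5 (racemic) | COc1cc2c3c(c1)oc1cc(ccc13)CCC1C=CC(O[Si](C)(C)C)=C(C1)Oc1ccc(cc1)CC2
F7 | step 3 | 2-[2-(4-chloro-2-fluorophenyl)-3,5-dihydroxyphenyl]-1,3-dioxolane | Oc1cc(O)c(-c2ccc(Cl)cc2F)c(C2OCCO2)c1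
F8 | step 3 | 2-(7-chloro-3-methoxydibenzofuran-1-yl)-1,3-dioxolane | COc1cc(C2OCCO2)c2c(c1)oc1cc(Cl)ccc12
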